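## Structural features

The target is a flavanone: benzene ring A is fused along C4a–C8a to the dihydropyranone ring C (O1, C2, C3, C4 carbonyl), and the 4-hydroxyphenyl ring B is attached to C2 by a single bond. Ring A is hexasubstituted; going round, it carries the C4 acyl carbon on C4a, OH on C5, a prenyl (3-methylbut-2-enyl) chain on C6, OH on C7, CH3 on C8 and the ring oxygen O1 on C8a, so it is a phloroglucinol core whose three oxygens all end up different. C2 (S) is the only stereocentre and has no stereogenic neighbour, but it is a benzylic ether carbon β to the C4 ketone and is lost whenever ring C opens to the 2'-hydroxychalcone (retro-oxa-Michael reaction), which base promotes and which free 5-OH and 4'-OH make easier. The second fragile element is the prenyl group: acid can add the flanking C5 or C7 hydroxyl across its double bond, hydrogenolysis and electrophilic oxidants or halogens attack it, and its CH2 is both benzylic and allylic. The real difficulty is regiochemical and not stereochemical: O1 must be bonded to the ring carbon next to the methyl-bearing C8 and not to the one next to the prenyl-bearing C6, although in any 2,4,6-trioxygenated ring A precursor these two positions ortho to C4a are almost indistinguishable. The key step exploits exactly this: ring A is built with oxygen only on C5 and C7 and with iodine on C8a, so the already (S)-configured C2 hydroxyl can be joined to C8a alone, which closes ring C at O1–C8a and fixes the C8-methyl/C6-prenyl pattern in the same event.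

## Logic of the disconnections

22 back to 21. The three aryl O–CH2OCH3 bonds (on O5, O7 and O4') are cut last. The phenols stay masked to the end because free 5-OH and 4'-OH make ring C open under base and would not survive the oxidation and metal-mediated steps. The gain is that every earlier intermediate is a neutral, base-stable ether. The forward step must be an acetal cleavage mild enough to leave the prenyl group between O5 and O7 uncyclised and C2 untouched.

21 back to 20. No skeletal bond is cut; the C4 carbonyl is traced back to a C4 carbinol. At the ketone level the ring-closure substrate would be a β-hydroxy ketone, which base dehydrates or cleaves, whereas the carbinol is inert to base. The gain is a ring-closure substrate without an enolisable carbonyl. The forward step needs a neutral oxidant that spares the trisubstituted alkene and the acetals; the configuration at C4 is irrelevant.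

20 back to 19 (the strategic cut). The O1–C8a bond is cut, opening ring C to an acyclic 1,3-diol with iodine on C8a. The cut is made here because the position of the halogen, not a choice between two similar phenols, then decides where O1 is attached. The gain is that the heterocycle disappears and two arenes joined by a three-carbon chain remain. The forward step must couple a secondary benzylic alkoxide to a doubly ortho-substituted, electron-rich aryl iodide without loss of iodine and without disturbing C2.

19 back to 18. The C2–H bond is cut, taking the C2 carbinol back to an aryl ketone. Aryl alkyl ketones are the best substrate class for catalyst-controlled hydride transfer, so the single stereocentre comes from a catalyst rather than from a chiral building block. The gain is an achiral-at-C2 precursor. The catalyst must override the racemic C4 carbinol, and the medium must not ionise that carbinol.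

18 back to 13 and 15. The C3–C4 bond is cut (aldol). This is the convergent point: a ring A aldehyde and a ring B methyl ketone of similar size. The gain is two simple monocyclic fragments. The forward step is a kinetic enolate addition to a hindered, non-enolisable aldehyde with a cold quench, because the adduct can revert or dehydrate.

13 back to 9. The C8a–I bond is cut. C8a–H is the only ring hydrogen left and lies ortho to the formyl carbon, so the masked aldehyde can direct metalation there; electrophilic iodination cannot reach a position meta to both oxygens. The gain is a halogen-free arene. The forward step must metalate a crowded ring C–H in preference to the benzylic–allylic CH2 and the methyl group.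

9 back to 6. The C4a–CHO bond is cut. C4a–H is the only ring hydrogen ortho to an acetal oxygen, so directed metalation is unambiguous. The gain is loss of the carbonyl carbon. The forward step must again favour ring over side-chain metalation.

6 back to 2 and 3. The C6–CH2 bond of the prenyl group is cut. The position between the two acetal oxygens is the most acidic and is best filled first, which also blocks it in later metalations. The gain is a commercial allylic bromide and a simple protected resorcinol. The forward step must couple at the primary carbon of the allyl system (SN2, not SN2'), which calls for copper.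

2 back to 1, and 15 back to 14. The O–CH2OCH3 bonds are cut. The acetal is chosen because it protects and also directs the metalations. The gain is two commercial phenols. The forward step is an ordinary O-alkylation.

## Other disconnections considered

Alternative 1: Ring A is cut at C8–C8a and C4a–C5. Ring C then arrives complete and enantiopure as the sulfinyl dihydropyranone A2, and C5–C8, with the prenyl group, the methyl group and both oxygens in place, arrive as the bis(silyloxy)diene A3 (trimethylsilyl groups assumed). In the forward step A3 would add through its methyl-bearing terminus to the enone β-carbon of A2 (the future C8a). The sulfinyl group would then be expelled to restore the enone, and the vinylogous enolate would acylate C4a with the ester carbon, giving after tautomerisation the aromatic ring A of A1.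
- In favour: the substitution pattern of ring A is written into the connectivity of A3, so the regiochemical problem is solved as securely as in the chosen plan (equal on this point). A1 appears with free 5-OH and 7-OH at the ketone level, so only one acetal remains and no oxidation is needed (better in protecting-group and redox economy). The prenyl group never meets an organolithium. The route is convergent, with a shorter longest linear sequence than the nine steps of the chosen plan (better).
- Against: C2 must be made first and carried through an acid- or base-mediated cascade while it is a p-alkoxybenzylic ether β to a carbonyl, the arrangement that ionises or ring-opens most easily. After the conjugate addition the enolate can also expel O1 and open ring C. A3 is substituted at both C6 and C8 and is a hindered, geometrically mixed nucleophile. A2 needs an asymmetric hetero-Diels–Alder reaction, sulfenylation and oxidation.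
- Comparison: the chosen plan relies on one well-understood bond formation that cannot touch C2, whereas this cascade strings several events together on a dihydropyranone acceptor. Total step counts should be similar (about ten); Alternative 1 is ahead in convergency, the chosen plan in the predictability of each step.

Alternative 2: Ring A is cut at C8–C8a, C6–C7 and C4a–C8a, giving the siloxycyclobutenone A5 (C8a, C6, C5, C4a) and the siloxypropyne A6 (C7, C8). In the forward step heating would open A5 by a four-electron process, the ketene so formed would add A6 in a (2+2) fashion, and a second four-electron opening followed by six-electron ring closure and tautomerisation would give the phenol A4.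
- In favour: the whole hexasubstituted ring forms in one reagent-free step, and O1 emerges as the only free hydroxyl while O5 and O7 are silylated. On regiochemical certainty this equals the chosen plan, and it is better in needing no directed metalation beside the prenyl group and in leaving C4a–H as a nucleophilic position.
- Against: the step builds neither ring C nor C2. C4a must afterwards be acylated and C2 set in a separate enantioselective operation. The obvious continuation through a 2'-hydroxychalcone closes O1–C2 by oxa-Michael addition, the reversible reaction by which flavanones racemise, so enantiocontrol is intrinsically weaker than in the chosen plan, where C2 is fixed before ring closure. A5 and A6 are not commercial and each needs several steps, and the ketene intermediates must not be diverted by the prenyl alkene at the temperatures required.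
- Comparison: structurally elegant for ring A, mechanistically clean in a thermal cascade, but longer overall and without a solution for the stereocentre.

Alternative 3: Ring C is cut at C2–C3. In the forward step a chiral dirhodium tetracarboxylate of the N-phthaloyl amino acid type (divalent rhodium) would convert the diazoketone A8 into a carbenoid at C3 that inserts into one of the two enantiotopic C–H bonds of the O1–CH2–aryl group, giving A7.
- In favour: ring C and C2 would be created together in one catalytic step at the ketone level, with no reduction–oxidation detour (better redox economy than the chosen plan). The stereocentre is made at the last C–C bond formation. The silyl ethers of A7 come off with buffered fluoride or very mild acid, which is gentler on the prenyl group (better endgame).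
- Against: A8 already contains O1 on C8a as a benzylic ether beside a differently protected O5, so the central regiochemical problem is moved into the synthesis of A8 and not solved by the key step. The acceptor-only carbenoid has faster options than insertion through a six-membered transition state: attack by the lone pair of O1 (five-membered oxonium ylide, then a 1,2-shift of the benzylic group to a benzofuranone), attack by the silyl ether oxygen on C5, and addition to the prenyl double bond. Enantiocontrol for six-membered-ring insertion of diazoketones is less developed than for five-membered cases. A8 would be made from a doubly ortho-substituted acid derivative by acylation of a diazoalkane, a hazardous operation.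
- Comparison: shorter on paper after A8, but selectivity would rest on subtle catalyst–substrate effects, whereas in the chosen plan each selectivity is enforced by connectivity.

Key step: step 8

Remark on the chemistry: the carbinol centre at C4 (C1 of the propane chain) of 18, 19 and 20 is carried as a mixture of both configurations because step 9 erases it; only C2 is controlled.

Remark on the structures: (3S) in 19 and (2S) in 20, 21 and 22 denote the same spatial arrangement (O > aryl > CH2 > H at this carbon throughout). Ring closure with retention therefore leads to the target enantiomer, and no structure needed correction. The diol is kept with both hydroxyls free. The reduction catalyst is fixed as the (S,S) enantiomer, and an electron-rich phenanthroline is specified for the ring closure.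

## Route

Step 1
Reactants: 1 4-methylresorcinol (4-methylbenzene-1,3-diol)
Product: 2 2,4-bis(methoxymethoxy)-1-methylbenzene
Conditions: MOMCl, i-Pr2NEt, CH2Cl2, 0 °C → rt
Reagents that add atoms: chloromethyl methyl ether (MOMCl), COCCl
Why: Williamson-type O-alkylation of both phenols by the reactive α-chloro ether; the MOM acetals are stable to the organolithium, copper and carbonate steps that follow and serve as directing groups for the metalations in steps 2 and 3.

Step 2
Reactants: 2 2,4-bis(methoxymethoxy)-1-methylbenzene; 3 prenyl bromide (1-bromo-3-methylbut-2-ene)
Product: 6 1,3-bis(methoxymethoxy)-4-methyl-2-(3-methylbut-2-enyl)benzene, via aryllithium 4 (not isolated), via arylcopper 5 (not isolated)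
Conditions: n-BuLi, THF, 0 °C; CuI (1 equiv), −40 °C; 3, −40 °C → rt
Reagents that add atoms: none
Why: Directed ortho-metalation: the ring C–H flanked by both MOM ethers (future C6) is the most acidic and doubly coordinated, so n-BuLi removes it selectively; transmetalation to the arylcopper 5 makes the coupling with the allylic bromide a clean SN2 substitution at the primary carbon.

Step 3
Reactants: 6 1,3-bis(methoxymethoxy)-4-methyl-2-(3-methylbut-2-enyl)benzene
Product: 9 2,4-bis(methoxymethoxy)-5-methyl-3-(3-methylbut-2-enyl)benzaldehyde, via aryllithium 7 (not isolated), via lithium hemiaminal alkoxide 8 (not isolated)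
Conditions: n-BuLi, TMEDA, THF, −20 → 0 °C; DMF, −78 °C → rt; H2O
Reagents that add atoms: N,N-dimethylformamide (DMF), CN(C)C=O
Why: Second directed ortho-metalation: after step 2 the only ring hydrogen ortho to a MOM ether is the one on the future C4a, so the regiochemistry is unambiguous; the aryllithium 7 adds to DMF and the tetrahedral adduct 8 holds the aldehyde oxidation level until aqueous hydrolysis (Bouveault-type formylation).

Step 4
Reactants: 9 2,4-bis(methoxymethoxy)-5-methyl-3-(3-methylbut-2-enyl)benzaldehyde
Product: 13 2-iodo-4,6-bis(methoxymethoxy)-3-methyl-5-(3-methylbut-2-enyl)benzaldehyde, via lithium amino alkoxide 10 (not isolated), via ring-lithiated amino alkoxide 11 (not isolated), via iodinated amino alkoxide 12 (not isolated)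
Conditions: LiN(Me)CH2CH2NMe2 (from MeNHCH2CH2NMe2 + n-BuLi), THF, −20 °C; n-BuLi (3 equiv), −20 °C; I2, −78 °C → rt; H2O
Reagents that add atoms: iodine, [I][I]
Why: Comins-type directed lithiation: the lithium amide adds to the aldehyde to give the α-amino alkoxide 10, which protects the carbonyl and chelates n-BuLi so that it removes the only remaining ring hydrogen (future C8a, ortho to the masked formyl group); iodine quench of 11 and hydrolysis of 12 release the iodo aldehyde. Electrophilic iodination could not reach this position, which is meta to both oxygens.

Step 5
Reactants: 14 4'-hydroxyacetophenone (1-(4-hydroxyphenyl)ethanone)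
Product: 15 1-[4-(methoxymethoxy)phenyl]ethanone
Conditions: MOMCl, i-Pr2NEt, CH2Cl2, 0 °C → rt
Reagents that add atoms: chloromethyl methyl ether (MOMCl), COCCl
Why: O-alkylation of the phenol as in step 1; the MOM ether tolerates enolate formation, transfer hydrogenation, carbonate at 110 °C and the periodinane, and is removed together with the other two in step 10.

Step 6
Reactants: 15 1-[4-(methoxymethoxy)phenyl]ethanone; 13 2-iodo-4,6-bis(methoxymethoxy)-3-methyl-5-(3-methylbut-2-enyl)benzaldehyde
Product: 18 3-hydroxy-3-[2-iodo-4,6-bis(methoxymethoxy)-3-methyl-5-(3-methylbut-2-enyl)phenyl]-1-[4-(methoxymethoxy)phenyl]propan-1-one (racemic), via lithium enolate 16 (not isolated), via lithium aldolate 17 (not isolated)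
Conditions: LiN(i-Pr)2, THF, −78 °C; 13, −78 °C; AcOH, −78 °C
Reagents that add atoms: none
Why: Crossed aldol addition of the kinetic lithium enolate 16 to the non-enolisable aldehyde 13 at −78 °C; quenching the aldolate 17 cold with AcOH prevents retro-aldol cleavage and E1cB dehydration to the enone. The new carbinol centre (future C4) is formed without control, which is acceptable because step 9 removes it.

Step 7
Reactants: 18 3-hydroxy-3-[2-iodo-4,6-bis(methoxymethoxy)-3-methyl-5-(3-methylbut-2-enyl)phenyl]-1-[4-(methoxymethoxy)phenyl]propan-1-one (racemic)
Product: 19 (3S)-1-[2-iodo-4,6-bis(methoxymethoxy)-3-methyl-5-(3-methylbut-2-enyl)phenyl]-3-[4-(methoxymethoxy)phenyl]propane-1,3-diol (both C1 epimers)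
Conditions: RuCl(p-cymene)[(S,S)-TsDPEN] (2 mol %), HCO2H–Et3N (5:2), CH2Cl2, 25 °C
Reagents that add atoms: none
Why: Noyori–Ikariya asymmetric transfer hydrogenation of an aryl ketone: the ruthenium hydride and the ligand N–H deliver hydride and proton through a six-membered transition state in which the aryl group of the ketone is held by a CH/π contact with the η6-cymene, so the (S,S) ligand sets the (S)-carbinol (future C2) irrespective of the remote racemic carbinol. The formate buffer is mild enough for the MOM ethers and leaves the aryl iodide and the alkene untouched.

Step 8
Reactants: 19 (3S)-1-[2-iodo-4,6-bis(methoxymethoxy)-3-methyl-5-(3-methylbut-2-enyl)phenyl]-3-[4-(methoxymethoxy)phenyl]propane-1,3-diol (both C1 epimers)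
Product: 20 (2S)-5,7-bis(methoxymethoxy)-2-[4-(methoxymethoxy)phenyl]-8-methyl-6-(3-methylbut-2-enyl)chroman-4-ol (both C4 epimers)
Conditions: CuI (20 mol %), 3,4,7,8-tetramethyl-1,10-phenanthroline (40 mol %), Cs2CO3 (2.5 equiv), toluene (0.02 M), 110 °C, Ar
Reagents that add atoms: none
Why: Cs2CO3 converts the C2 hydroxyl into its alkoxide, which binds phenanthroline-ligated univalent copper; intramolecular oxidative addition of the C8a–I bond gives an aryl alkoxide of trivalent copper (a seven-membered cupracycle through Cu, O1, C2, C3, C4, C4a and C8a), and C–O reductive elimination releases the aryl ether and univalent copper. The closest known reaction type is the Ullmann-type copper-catalysed O-arylation of secondary alcohols with aryl iodides under phenanthroline ligands, which is established for intramolecular closure of 3-(2-haloaryl)propanols to chromans. Ring C is closed as a six-membered ring by attack of O1 on C8a with the breaking C–I bond outside the new ring (exo-type closure at an sp2 carbon). No stereocentre is created: no bond to C2 is made or broken, so the (S) configuration from step 7 is retained, and both C4 epimers cyclise. Regioselectivity is secured by the substrate, because C8a is the only halogen-bearing carbon and C5 is already an acetal oxygen. Chemoselectivity between the two hydroxyls is secured by ring size, since the C4 oxygen could reach C8a only through a four-membered benzoxete, and intermolecular arylation is held back by high dilution and by the crowding of C8a. The electron-rich tetramethylphenanthroline is chosen because oxidative addition at this electron-rich, doubly ortho-substituted iodide is expected to be the slow event, and oxygen is excluded so that the benzylic carbinols are not oxidised.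

Step 9
Reactants: 20 (2S)-5,7-bis(methoxymethoxy)-2-[4-(methoxymethoxy)phenyl]-8-methyl-6-(3-methylbut-2-enyl)chroman-4-ol (both C4 epimers)
Product: 21 (2S)-5,7-bis(methoxymethoxy)-2-[4-(methoxymethoxy)phenyl]-8-methyl-6-(3-methylbut-2-enyl)chroman-4-one
Conditions: Dess–Martin periodinane, NaHCO3, CH2Cl2, 0 °C → rt
Reagents that add atoms: none
Why: Dess–Martin oxidation (alkoxy exchange at hypervalent iodine, then loss of the carbinol hydrogen) converts both C4 epimers into the single ketone under buffered, near-neutral conditions that spare the trisubstituted alkene and the acetals; C2 is not enolisable and, without base, ring C does not open, so the configuration is kept.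

Step 10
Reactants: 21 (2S)-5,7-bis(methoxymethoxy)-2-[4-(methoxymethoxy)phenyl]-8-methyl-6-(3-methylbut-2-enyl)chroman-4-one
Product: 22 (2S)-5,7-dihydroxy-2-(4-hydroxyphenyl)-8-methyl-6-(3-methylbut-2-enyl)chroman-4-one (5,7,4'-trihydroxy-8-methyl-6-prenylflavanone)
Conditions: 3 M HCl (aq), MeOH, 40 °C
Reagents that add atoms: none
Why: Acid-catalysed acetal exchange with methanol removes the three MOM groups as dimethoxymethane; the 5-O-acetal next to the carbonyl and the crowded 7-O-acetal are especially labile, which allows dilute acid, moderate temperature and a short reaction time, conditions commonly tolerated by C-prenylated polyphenols, so that addition of O5 or O7 to the prenyl double bond and acid-mediated opening of ring C at C2 should stay slow.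

## Compound list

1 | 4-methylresorcinol (4-methylbenzene-1,3-diol) | Cc1ccc(O)cc1O | starting material
2 | 2,4-bis(methoxymethoxy)-1-methylbenzene | Cc1ccc(OCOC)cc1OCOC | intermediate
3 | prenyl bromide (1-bromo-3-methylbut-2-ene) | CC(C)=CCBr | starting material
4 | [2,6-bis(methoxymethoxy)-3-methylphenyl]lithium | [Li]c1c(OCOC)ccc(C)c1OCOC | intermediate (not isolated)
5 | [2,6-bis(methoxymethoxy)-3-methylphenyl]copper (univalent copper) | [Cu]c1c(OCOC)ccc(C)c1OCOC | intermediate (not isolated)
6 | 1,3-bis(methoxymethoxy)-4-methyl-2-(3-methylbut-2-enyl)benzene | CC(C)=CCc1c(OCOC)ccc(C)c1OCOC | intermediate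
7 | [2,4-bis(methoxymethoxy)-5-methyl-3-(3-methylbut-2-enyl)phenyl]lithium | [Li]c1cc(C)c(OCOC)c(CC=C(C)C)c1OCOC | intermediate (not isolated)
8 | lithium [2,4-bis(methoxymethoxy)-5-methyl-3-(3-methylbut-2-enyl)phenyl](dimethylamino)methanolate (racemic) | [Li]OC(N(C)C)c1cc(C)c(OCOC)c(CC=C(C)C)c1OCOC | intermediate (not isolated)
9 | 2,4-bis(methoxymethoxy)-5-methyl-3-(3-methylbut-2-enyl)benzaldehyde | O=Cc1cc(C)c(OCOC)c(CC=C(C)C)c1OCOC | intermediate
10 | lithium [2,4-bis(methoxymethoxy)-5-methyl-3-(3-methylbut-2-enyl)phenyl]{[2-(dimethylamino)ethyl](methyl)amino}methanolate (racemic) | [Li]OC(N(C)CCN(C)C)c1cc(C)c(OCOC)c(CC=C(C)C)c1OCOC | intermediate (not isolated)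
11 | lithium {[2-(dimethylamino)ethyl](methyl)amino}[2-lithio-4,6-bis(methoxymethoxy)-3-methyl-5-(3-methylbut-2-enyl)phenyl]methanolate (racemic) | [Li]OC(N(C)CCN(C)C)c1c([Li])c(C)c(OCOC)c(CC=C(C)C)c1OCOC | intermediate (not isolated)
12 | lithium {[2-(dimethylamino)ethyl](methyl)amino}[2-iodo-4,6-bis(methoxymethoxy)-3-methyl-5-(3-methylbut-2-enyl)phenyl]methanolate (racemic) | [Li]OC(N(C)CCN(C)C)c1c(I)c(C)c(OCOC)c(CC=C(C)C)c1OCOC | intermediate (not isolated)
13 | 2-iodo-4,6-bis(methoxymethoxy)-3-methyl-5-(3-methylbut-2-enyl)benzaldehyde | O=Cc1c(I)c(C)c(OCOC)c(CC=C(C)C)c1OCOC | intermediate
14 | 4'-hydroxyacetophenone (1-(4-hydroxyphenyl)ethanone) | CC(=O)c1ccc(O)cc1 | starting material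
15 | 1-[4-(methoxymethoxy)phenyl]ethanone | CC(=O)c1ccc(OCOC)cc1 | intermediate
16 | lithium 1-[4-(methoxymethoxy)phenyl]ethenolate | C=C(O[Li])c1ccc(OCOC)cc1 | intermediate (not isolated)
17 | lithium 1-[2-iodo-4,6-bis(methoxymethoxy)-3-methyl-5-(3-methylbut-2-enyl)phenyl]-3-[4-(methoxymethoxy)phenyl]-3-oxopropan-1-olate (racemic) | [Li]OC(CC(=O)c1ccc(OCOC)cc1)c1c(I)c(C)c(OCOC)c(CC=C(C)C)c1OCOC | intermediate (not isolated)
18 | 3-hydroxy-3-[2-iodo-4,6-bis(methoxymethoxy)-3-methyl-5-(3-methylbut-2-enyl)phenyl]-1-[4-(methoxymethoxy)phenyl]propan-1-one (racemic) | CC(C)=CCc1c(OCOC)c(C)c(I)c(C(O)CC(=O)c2ccc(OCOC)cc2)c1OCOC | intermediate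
19 | (3S)-1-[2-iodo-4,6-bis(methoxymethoxy)-3-methyl-5-(3-methylbut-2-enyl)phenyl]-3-[4-(methoxymethoxy)phenyl]propane-1,3-diol (both C1 epimers) | CC(C)=CCc1c(OCOC)c(C)c(I)c(C(O)C[C@H](O)c2ccc(OCOC)cc2)c1OCOC | intermediate
20 | (2S)-5,7-bis(methoxymethoxy)-2-[4-(methoxymethoxy)phenyl]-8-methyl-6-(3-methylbut-2-enyl)chroman-4-ol (both C4 epimers) | CC(C)=CCc1c(OCOC)c(C)c2c(c1OCOC)C(O)C[C@@H](c1ccc(OCOC)cc1)O2 | intermediate
21 | (2S)-5,7-bis(methoxymethoxy)-2-[4-(methoxymethoxy)phenyl]-8-methyl-6-(3-methylbut-2-enyl)chroman-4-one | CC(C)=CCc1c(OCOC)c(C)c2c(c1OCOC)C(=O)C[C@@H](c1ccc(OCOC)cc1)O2 | intermediate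
22 | (2S)-5,7-dihydroxy-2-(4-hydroxyphenyl)-8-methyl-6-(3-methylbut-2-enyl)chroman-4-one | CC(C)=CCc1c(O)c(C)c2c(c1O)C(=O)C[C@@H](c1ccc(O)cc1)O2 | target

## Step count and least certain steps

Total step count: 10. Longest linear sequence: 9 (steps 1, 2, 3, 4, 6, 7, 8, 9, 10); step 5 is a one-step side branch.

Step 8 (key step). Most likely failure: reductive loss of iodine, or stalling. The neighbouring C4 alkoxide can chelate the aryl–copper intermediate and act as a hydride donor, and oxidative addition at an electron-rich C–I bond flanked by two ortho substituents may be slow enough for thermal decomposition to overtake ring closure. Fallback: it sets out from 18. The C4 hydroxyl is silylated (TBSOTf, 2,6-lutidine, CH2Cl2, −78 °C) to the tert-butyldimethylsilyl ether F1, and the ketone is reduced as in step 7 to the (S)-carbinol F2. Ring C is then closed on this mono-alcohol by palladium-catalysed intramolecular etherification (Pd(OAc)2, a divalent palladium precatalyst reduced in the flask to zerovalent palladium, with t-BuXPhos and Cs2CO3 in toluene at 80 °C). This is a different catalytic cycle, better suited to hindered electron-rich aryl halides, and the silyl group has removed the neighbouring alkoxide that would otherwise feed β-hydride elimination. The resulting 4-silyloxyflavan F3 is desilylated with Bu4NF and the route is rejoined at 20.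

Step 4. Most likely failure: competing deprotonation at the benzylic–allylic CH2 of the prenyl group or at the C8 methyl during the long exposure to excess n-BuLi, together with slow metalation of a ring C–H squeezed between the amino alkoxide and the methyl group. Fallback: it sets out from 6. The aryllithium is generated as in step 3 but trapped with ClC(O)NEt2 to give the diethylamide F4. The tertiary amide, a much stronger director, allows ortho-lithiation with s-BuLi/TMEDA in THF at −78 °C within a short time, and iodine quench gives the iodo amide F5. Cp2Zr(H)Cl (tetravalent zirconium hydride) in THF at rt then reduces the tertiary amide to the aldehyde, sparing the aryl iodide and the trisubstituted alkene, and the route is rejoined at 13.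

Step 3. Most likely failure: loss of site control, because the MOM ether on the future O5 can deliver n-BuLi either to the ring C–H or to the prenyl CH2 that it also flanks, giving side-chain metalation and a mixture after the DMF quench. Fallback: it sets out from 1 and brings in the prenyl group after the formyl group. Vilsmeier–Haack formylation (POCl3, DMF, then aqueous hydrolysis) attacks the position para to one hydroxyl and ortho to the other and gives 2,4-dihydroxy-5-methylbenzaldehyde F6. MOMCl/i-Pr2NEt converts it into the bis-MOM aldehyde F7. The aldehyde is masked in the flask as its α-amino alkoxide with lithium 4-methylpiperazin-1-ide (a weakly directing amide), so that n-BuLi metalates the position between the two acetal oxygens. CuI and 3 then install the prenyl group, and aqueous work-up returns the aldehyde, rejoining the route at 9.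

Step 7. Most likely failure: ionisation or elimination of the doubly activated benzylic C4 carbinol in the formic acid medium (dehydration to the enone) or retro-aldol cleavage, and weaker facial control if the free β-hydroxyl binds ruthenium. Fallback: it sets out from 18. Et3SiOTf/2,6-lutidine (CH2Cl2, −78 °C) gives the triethylsilyl ether F8. Corey–Bakshi–Shibata reduction with the (R)-configured B-methyl oxazaborolidine and catecholborane (toluene, −78 °C), which is aprotic, non-acidic and does not hydroborate the alkene, gives the (S)-carbinol F9. Bu4NF buffered with AcOH removes the silyl group, and the route is rejoined at 19.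

## Further compounds

F1 | step 8 | 3-(tert-butyldimethylsilyloxy)-3-[2-iodo-4,6-bis(methoxymethoxy)-3-methyl-5-(3-methylbut-2-enyl)phenyl]-1-[4-(methoxymethoxy)phenyl]propan-1-one (racemic) | CC(C)=CCc1c(OCOC)c(C)c(I)c(C(CC(=O)c2ccc(OCOC)cc2)O[Si](C)(C)C(C)(C)C)c1OCOC
F2 | step 8 | (1S)-3-(tert-butyldimethylsilyloxy)-3-[2-iodo-4,6-bis(methoxymethoxy)-3-methyl-5-(3-methylbut-2-enyl)phenyl]-1-[4-(methoxymethoxy)phenyl]propan-1-ol (both C3 epimers) | CC(C)=CCc1c(OCOC)c(C)c(I)c(C(C[C@H](O)c2ccc(OCOC)cc2)O[Si](C)(C)C(C)(C)C)c1OCOC
F3 | step 8 | tert-butyl{[(2S)-5,7-bis(methoxymethoxy)-2-[4-(methoxymethoxy)phenyl]-8-methyl-6-(3-methylbut-2-enyl)chroman-4-yl]oxy}dimethylsilane (both C4 epimers) | CC(C)=CCc1c(OCOC)c(C)c2c(c1OCOC)C(O[Si](C)(C)C(C)(C)C)C[C@@H](c1ccc(OCOC)cc1)O2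
F4 | step 4 | N,N-diethyl-2,4-bis(methoxymethoxy)-5-methyl-3-(3-methylbut-2-enyl)benzamide | CCN(CC)C(=O)c1cc(C)c(OCOC)c(CC=C(C)C)c1OCOC
F5 | step 4 | N,N-diethyl-2-iodo-4,6-bis(methoxymethoxy)-3-methyl-5-(3-methylbut-2-enyl)benzamide | CCN(CC)C(=O)c1c(I)c(C)c(OCOC)c(CC=C(C)C)c1OCOC
F6 | step 3 | 2,4-dihydroxy-5-methylbenzaldehyde | Cc1cc(C=O)c(O)cc1O
F7 | step 3 | 2,4-bis(methoxymethoxy)-5-methylbenzaldehyde | Cc1cc(C=O)c(OCOC)cc1OCOC
F8 | step 7 | 3-[2-iodo-4,6-bis(methoxymethoxy)-3-methyl-5-(3-methylbut-2-enyl)phenyl]-1-[4-(methoxymethoxy)phenyl]-3-(triethylsilyloxy)propan-1-one (racemic) | CC(C)=CCc1c(OCOC)c(C)c(I)c(C(CC(=O)c2ccc(OCOC)cc2)O[Si](CC)(CC)CC)c1OCOC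
F9 | step 7 | (1S)-3-[2-iodo-4,6-bis(methoxymethoxy)-3-methyl-5-(3-methylbut-2-enyl)phenyl]-1-[4-(methoxymethoxy)phenyl]-3-(triethylsilyloxy)propan-1-ol (both C3 epimers) | CC(C)=CCc1c(OCOC)c(C)c(I)c(C(C[C@H](O)c2ccc(OCOC)cc2)O[Si](CC)(CC)CC)c1OCOC
A1 | alternative 1 | (2S)-5,7-dihydroxy-2-[4-(methoxymethoxy)phenyl]-8-methyl-6-(3-methylbut-2-enyl)chroman-4-one | CC(C)=CCc1c(O)c(C)c2c(c1O)C(=O)C[C@@H](c1ccc(OCOC)cc1)O2
A2 | alternative 1 | (2S)-2-[4-(methoxymethoxy)phenyl]-5-(phenylsulfinyl)-2,3-dihydro-4H-pyran-4-one (either configuration at sulfur) | O=C1C[C@@H](c2ccc(OCOC)cc2)OC=C1S(=O)c1ccccc1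
A3 | alternative 1 | 1-methoxy-2-(3-methylbut-2-enyl)-1,3-bis(trimethylsilyloxy)penta-1,3-diene (double-bond geometry not defined) | CC=C(O[Si](C)(C)C)C(CC=C(C)C)=C(OC)O[Si](C)(C)C
A4 | alternative 2 | 2-methyl-4-(3-methylbut-2-enyl)-3,5-bis(triisopropylsilyloxy)phenol | CC(C)=CCc1c(O[Si](C(C)C)(C(C)C)C(C)C)c(C)c(O)cc1O[Si](C(C)C)(C(C)C)C(C)C
A5 | alternative 2 | 2-(3-methylbut-2-enyl)-3-(triisopropylsilyloxy)cyclobut-2-en-1-one | CC(C)=CCC1=C(O[Si](C(C)C)(C(C)C)C(C)C)CC1=O
A6 | alternative 2 | triisopropyl(prop-1-ynyloxy)silane | CC#CO[Si](C(C)C)(C(C)C)C(C)C
A7 | alternative 3 | (2S)-5,7-bis(tert-butyldimethylsilyloxy)-2-[4-(tert-butyldimethylsilyloxy)phenyl]-8-methyl-6-(3-methylbut-2-enyl)chroman-4-one | CC(C)=CCc1c(O[Si](C)(C)C(C)(C)C)c(C)c2c(c1O[Si](C)(C)C(C)(C)C)C(=O)C[C@@H](c1ccc(O[Si](C)(C)C(C)(C)C)cc1)O2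
A8 | alternative 3 | 1-[2,4-bis(tert-butyldimethylsilyloxy)-6-{[4-(tert-butyldimethylsilyloxy)phenyl]methoxy}-5-methyl-3-(3-methylbut-2-enyl)phenyl]-2-diazoethanone | CC(C)=CCc1c(O[Si](C)(C)C(C)(C)C)c(C)c(OCc2ccc(O[Si](C)(C)C(C)(C)C)cc2)c(C(=O)C=[N+]=[N-])c1O[Si](C)(C)C(C)(C)C
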